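**Strategy**

The oxolane is opened at the O1–C5 bond (O1; C2 bears the trisubstituted aryl ring B; C3 and C4 the methyls; C5 the 4-hydroxyphenyl ring A). Because ring A carries a free para-hydroxyl, C5 and ring A can become a para-quinone methide. The C2 hydroxyl then adds to C5 in a 5-exo-trig oxa-1,6-addition that closes the ring and sets C5 trans to the C4 methyl. The precursor is an open-chain 1,4-diol whose C2–C4 stereotriad comes from rhodium-catalysed desymmetrisation of meso-2,3-dimethylsuccinic anhydride with an arylzinc and a Felkin reduction; the side-chain stereocentre comes from iridium-catalysed asymmetric hydrogenation.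

Key step: step 10

**Remarks on the chemistry**

- Assumption: the sense of induction of the iridium–phosphinooxazoline catalyst (step 4) and of the rhodium–phosphoramidite catalyst (step 6) is taken to follow the parent substrates of each catalyst class; if either delivers the mirror-image sense, the antipodal ligand is used.
- Ring C is the 4-hydroxyphenyl ring of the side chain. In names, ArB stands for the protected ring-B group 4-(benzyloxy)-3-[(2R)-1-[4-(benzyloxy)phenyl]propan-2-yl]phenyl.

**Route**

Step 1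
Reactants: 1 5-bromo-2-hydroxybenzaldehyde
Product: 2 2-(benzyloxy)-5-bromobenzaldehyde
Conditions: BnBr, K2CO3, DMF, rt
Reagents that add atoms: benzyl bromide, BrCc1ccccc1
Why: Williamson ether synthesis, in which the phenoxide is alkylated by the benzylic bromide while the aldehyde and the aryl bromide are untouched.

Step 2
Reactants: 2 2-(benzyloxy)-5-bromobenzaldehyde
Product: 3 1-(benzyloxy)-4-bromo-2-ethynylbenzene
Conditions: dimethyl (1-diazo-2-oxopropyl)phosphonate, K2CO3, MeOH, rt
Reagents that add atoms: dimethyl (1-diazo-2-oxopropyl)phosphonate, CC(=O)C(=[N+]=[N-])P(=O)(OC)OC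
Why: Seyferth–Gilbert homologation in its Ohira–Bestmann form should turn the aryl aldehyde into the terminal alkyne under mild methanolic base that leaves the aryl bromide and the benzyl ether alone.

Step 3
Reactants: 3 1-(benzyloxy)-4-bromo-2-ethynylbenzene; 4 1-(benzyloxy)-4-iodobenzene
Product: 6 1-(benzyloxy)-2-[(1E)-1-[4-(benzyloxy)phenyl]prop-1-en-2-yl]-4-bromobenzene, via alkenylalane 5 (not isolated)
Conditions: Me3Al, Cp2ZrCl2 (20 mol %), CH2Cl2, 0 °C → rt; then 4, Pd(PPh3)4 (5 mol %), ZnCl2 (cat.), THF, rt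
Reagents that add atoms: trimethylaluminium, C[Al](C)C
Why: Zirconium-catalysed methylalumination (Negishi carboalumination) adds methyl and aluminium syn across the alkyne with methyl on the aryl-bearing carbon, and the Negishi cross-coupling that follows proceeds with retention and should engage the aryl iodide of 4 in preference to the aryl bromide, so the E geometry is fixed by the syn addition.

Step 4
Reactants: 6 1-(benzyloxy)-2-[(1E)-1-[4-(benzyloxy)phenyl]prop-1-en-2-yl]-4-bromobenzene
Product: 7 1-(benzyloxy)-2-[(2R)-1-[4-(benzyloxy)phenyl]propan-2-yl]-4-bromobenzene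
Conditions: [Ir(cod)((S)-tBu-PHOX)]BArF (1 mol %), H2 (50 bar), CH2Cl2, rt
Reagents that add atoms: none
Why: Iridium–phosphinooxazoline-catalysed asymmetric hydrogenation of an unfunctionalised E-trisubstituted aryl alkene (the α-methylstilbene class) should deliver hydrogen to the enantioface chosen by the chiral P,N ligand and so set the (R) benzylic stereocentre, while the aryl bromide and benzyl ethers are inert to the homogeneous catalyst.

Step 5
Reactants: 8 meso-2,3-dimethylsuccinic acid
Product: 9 meso-2,3-dimethylsuccinic anhydride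
Conditions: AcCl, reflux
Reagents that add atoms: none
Why: Cyclodehydration of the 1,4-diacid by acetyl chloride gives the five-membered anhydride without touching either stereocentre, so the cis (meso) arrangement of the methyls is kept.

Step 6
Reactants: 7 1-(benzyloxy)-2-[(2R)-1-[4-(benzyloxy)phenyl]propan-2-yl]-4-bromobenzene; 9 meso-2,3-dimethylsuccinic anhydride
Product: 12 (2S,3R)-4-ArB-2,3-dimethyl-4-oxobutanoic acid, via aryllithium 10 (not isolated), via arylzinc chloride 11 (not isolated)
Conditions: n-BuLi, THF, −78 °C; ZnCl2, −78 °C → rt; then 9, [Rh(cod)Cl]2 (2.5 mol %), (R,R)-(TADDOL)P–NMe2 phosphoramidite (5 mol %), THF–DMF, 50 °C; aq. HCl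
Reagents that add atoms: none
Why: Bromine–lithium exchange and transmetalation give an arylzinc that should undergo rhodium-catalysed enantioselective desymmetrising cross-coupling with the cyclic meso anhydride, the chiral phosphoramidite–rhodium complex selecting one of the two enantiotopic acyl–oxygen bonds, so that the later C3 (R) and C4 (S) are fixed in absolute terms while their cis-dimethyl relationship is inherited from 9.

Step 7
Reactants: 12 (2S,3R)-4-ArB-2,3-dimethyl-4-oxobutanoic acid
Product: 14 (3S,4R,5R)-5-ArB-3,4-dimethyloxolan-2-one, via hydroxy acid 13 (not isolated)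
Conditions: LiBH(s-Bu)3, THF, −78 °C; then 2 M HCl, rt
Reagents that add atoms: none
Why: Felkin–Anh-controlled reduction of the aryl ketone by the bulky hydride (attack anti to the CH(CH3)CO2Li branch on the α-carbon) should give the (4R) alcohol anti to the neighbouring methyl, and acid-induced lactonisation then closes the γ-lactone with ring B trans to that methyl.

Step 8
Reactants: 14 (3S,4R,5R)-5-ArB-3,4-dimethyloxolan-2-one
Product: 15 (3S,4R,5R)-5-ArB-3,4-dimethyloxolan-2-ol (anomer mixture)
Conditions: i-Bu2AlH, CH2Cl2, −78 °C; aq. potassium sodium tartrate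
Reagents that add atoms: none
Why: Partial reduction of the γ-lactone with i-Bu2AlH at low temperature stops at the stable aluminium hemiacetal and should give the lactol with the three stereocentres untouched.

Step 9
Reactants: 15 (3S,4R,5R)-5-ArB-3,4-dimethyloxolan-2-ol; 16 (4-bromophenoxy)trimethylsilane
Product: 19 (1RS,2S,3R,4R)-4-ArB-1-(4-hydroxyphenyl)-2,3-dimethylbutane-1,4-diol, via Grignard reagent 17 (not isolated), via silyl ether diol 18 (not isolated)
Conditions: 16, Mg, THF, 40 °C; then 15 (17 in 3 equiv), 0 °C → rt; aq. NH4Cl; then K2CO3, MeOH, 0 °C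
Reagents that add atoms: none
Why: Grignard addition to the lactol, which reacts through its open γ-hydroxy aldehyde form after deprotonation by the first equivalent, installs ring A, and mild methanolysis removes the labile aryl trimethylsilyl ether; the configuration of the new carbinol carbon is irrelevant because that carbon becomes planar in step 10.

Step 10
Reactants: 19 (1RS,2S,3R,4R)-4-ArB-1-(4-hydroxyphenyl)-2,3-dimethylbutane-1,4-diol
Product: 21 (2R,3R,4S,5S)-2-ArB-5-(4-hydroxyphenyl)-3,4-dimethyloxolane, via quinone methide 20 (not isolated)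
Conditions: PPTS (10 mol %), CH2Cl2, rt
Reagents that add atoms: none
Why: PPTS assists loss of water from the C5 carbinol, whose para-hydroxyphenyl ring A collapses to the para-quinone methide 20, so both C5 epimers of 19 converge on one planar intermediate. The C2 hydroxyl then adds to the exocyclic methide carbon C5 in an intramolecular oxa-1,6-conjugate addition that rearomatises ring A; the closest known reaction type is the biomimetic quinone-methide cycloetherification of 1,4-diarylbutane-1,4-diols to 2,5-diaryloxolane lignans. The oxolane closes in 5-exo-trig mode, the O1–C5 bond being the one formed. The new C5 stereocentre is controlled by the adjacent C4 methyl: in the envelope transition state the dienone ring should lie anti to that methyl, giving 4,5-trans and hence 2,5-cis, which is also the thermodynamically preferred arrangement should the closure be reversible. The step needs activation of C5 in preference to the second benzylic carbinol C2, and this is secured by the free para-hydroxyl of ring A (only it can form a neutral quinone methide), whereas ring B carries a benzyl ether and should ionise far more slowly under the weak acid; Friedel–Crafts closure to an aryltetralin is disfavoured because the attacking position of ring B is meta to its oxygen.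

Step 11
Reactants: 21 (2R,3R,4S,5S)-2-ArB-5-(4-hydroxyphenyl)-3,4-dimethyloxolane
Product: 22 (2R,3R,4S,5S)-2-{4-hydroxy-3-[(2R)-1-(4-hydroxyphenyl)propan-2-yl]phenyl}-5-(4-hydroxyphenyl)-3,4-dimethyloxolane (target)
Conditions: H2 (1 atm), Pd/C (10 %), EtOAc, rt
Reagents that add atoms: none
Why: Hydrogenolysis of the two aryl benzyl ethers over Pd/C should be much faster than cleavage of the ring benzylic C–O bonds of the 2,5-diaryloxolane in a neutral solvent, so no stereocentre is touched.

**Compound list**

1 | 5-bromo-2-hydroxybenzaldehyde | O=Cc1cc(Br)ccc1O | starting material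
2 | 2-(benzyloxy)-5-bromobenzaldehyde | O=Cc1cc(Br)ccc1OCc1ccccc1 | intermediate
3 | 1-(benzyloxy)-4-bromo-2-ethynylbenzene | C#Cc1cc(Br)ccc1OCc1ccccc1 | intermediate
4 | 1-(benzyloxy)-4-iodobenzene | Ic1ccc(OCc2ccccc2)cc1 | starting material
5 | [(1E)-2-[2-(benzyloxy)-5-bromophenyl]prop-1-en-1-yl]dimethylalane | C/C(=C\[Al](C)C)c1cc(Br)ccc1OCc1ccccc1 | intermediate
6 | 1-(benzyloxy)-2-[(1E)-1-[4-(benzyloxy)phenyl]prop-1-en-2-yl]-4-bromobenzene | C/C(=C\c1ccc(OCc2ccccc2)cc1)c1cc(Br)ccc1OCc1ccccc1 | intermediate
7 | 1-(benzyloxy)-2-[(2R)-1-[4-(benzyloxy)phenyl]propan-2-yl]-4-bromobenzene | C[C@H](Cc1ccc(OCc2ccccc2)cc1)c1cc(Br)ccc1OCc1ccccc1 | intermediate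
8 | meso-2,3-dimethylsuccinic acid, (2R,3S)-2,3-dimethylbutanedioic acid | C[C@@H](C(=O)O)[C@H](C)C(=O)O | starting material
9 | meso-2,3-dimethylsuccinic anhydride, (3R,4S)-3,4-dimethyloxolane-2,5-dione | C[C@@H]1[C@H](C)C(=O)OC1=O | intermediate
10 | {4-(benzyloxy)-3-[(2R)-1-[4-(benzyloxy)phenyl]propan-2-yl]phenyl}lithium | C[C@H](Cc1ccc(OCc2ccccc2)cc1)c1cc([Li])ccc1OCc1ccccc1 | intermediate
11 | {4-(benzyloxy)-3-[(2R)-1-[4-(benzyloxy)phenyl]propan-2-yl]phenyl}zinc chloride | C[C@H](Cc1ccc(OCc2ccccc2)cc1)c1cc([Zn]Cl)ccc1OCc1ccccc1 | intermediate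
12 | (2S,3R)-4-{4-(benzyloxy)-3-[(2R)-1-[4-(benzyloxy)phenyl]propan-2-yl]phenyl}-2,3-dimethyl-4-oxobutanoic acid | C[C@@H](C(=O)c1ccc(OCc2ccccc2)c([C@H](C)Cc2ccc(OCc3ccccc3)cc2)c1)[C@H](C)C(=O)O | intermediate
13 | (2S,3R,4R)-4-{4-(benzyloxy)-3-[(2R)-1-[4-(benzyloxy)phenyl]propan-2-yl]phenyl}-4-hydroxy-2,3-dimethylbutanoic acid | C[C@@H]([C@@H](O)c1ccc(OCc2ccccc2)c([C@H](C)Cc2ccc(OCc3ccccc3)cc2)c1)[C@H](C)C(=O)O | intermediate
14 | (3S,4R,5R)-5-{4-(benzyloxy)-3-[(2R)-1-[4-(benzyloxy)phenyl]propan-2-yl]phenyl}-3,4-dimethyloxolan-2-one | C[C@@H]1[C@H](C)C(=O)O[C@H]1c1ccc(OCc2ccccc2)c([C@H](C)Cc2ccc(OCc3ccccc3)cc2)c1 | intermediate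
15 | (3S,4R,5R)-5-{4-(benzyloxy)-3-[(2R)-1-[4-(benzyloxy)phenyl]propan-2-yl]phenyl}-3,4-dimethyloxolan-2-ol (anomer mixture) | C[C@@H]1[C@H](C)C(O)O[C@H]1c1ccc(OCc2ccccc2)c([C@H](C)Cc2ccc(OCc3ccccc3)cc2)c1 | intermediate
16 | (4-bromophenoxy)trimethylsilane | C[Si](C)(C)Oc1ccc(Br)cc1 | starting material
17 | [4-(trimethylsilyloxy)phenyl]magnesium bromide | C[Si](C)(C)Oc1ccc([Mg]Br)cc1 | intermediate
18 | (1RS,2S,3R,4R)-4-{4-(benzyloxy)-3-[(2R)-1-[4-(benzyloxy)phenyl]propan-2-yl]phenyl}-2,3-dimethyl-1-[4-(trimethylsilyloxy)phenyl]butane-1,4-diol | C[C@@H]([C@@H](O)c1ccc(OCc2ccccc2)c([C@H](C)Cc2ccc(OCc3ccccc3)cc2)c1)[C@H](C)C(O)c1ccc(O[Si](C)(C)C)cc1 | intermediate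
19 | (1RS,2S,3R,4R)-4-{4-(benzyloxy)-3-[(2R)-1-[4-(benzyloxy)phenyl]propan-2-yl]phenyl}-1-(4-hydroxyphenyl)-2,3-dimethylbutane-1,4-diol | C[C@@H]([C@@H](O)c1ccc(OCc2ccccc2)c([C@H](C)Cc2ccc(OCc3ccccc3)cc2)c1)[C@H](C)C(O)c1ccc(O)cc1 | intermediate
20 | 4-[(2R,3R,4R)-4-{4-(benzyloxy)-3-[(2R)-1-[4-(benzyloxy)phenyl]propan-2-yl]phenyl}-4-hydroxy-2,3-dimethylbutylidene]cyclohexa-2,5-dien-1-one (para-quinone methide) | C[C@@H]([C@@H](O)c1ccc(OCc2ccccc2)c([C@H](C)Cc2ccc(OCc3ccccc3)cc2)c1)[C@H](C)C=C1C=CC(=O)C=C1 | intermediate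
21 | (2R,3R,4S,5S)-2-{4-(benzyloxy)-3-[(2R)-1-[4-(benzyloxy)phenyl]propan-2-yl]phenyl}-5-(4-hydroxyphenyl)-3,4-dimethyloxolane | C[C@@H]1[C@H](C)[C@@H](c2ccc(O)cc2)O[C@H]1c1ccc(OCc2ccccc2)c([C@H](C)Cc2ccc(OCc3ccccc3)cc2)c1 | intermediate
22 | (2R,3R,4S,5S)-2-{4-hydroxy-3-[(2R)-1-(4-hydroxyphenyl)propan-2-yl]phenyl}-5-(4-hydroxyphenyl)-3,4-dimethyloxolane | C[C@@H]1[C@H](C)[C@@H](c2ccc(O)cc2)O[C@H]1c1ccc(O)c([C@H](C)Cc2ccc(O)cc2)c1 | target

**Count and risks**

Total step count: 11. Longest linear sequence: 10 steps (steps 1–4 and 6–11; step 5 is a one-step side branch).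

Steps most likely to fail:

1. Step 6. The two enantiotopic acyl–oxygen bonds of 9 may be discriminated incompletely, or transfer of the hindered, ether-rich aryl group from zinc to rhodium may be slow enough for uncatalysed opening to erode the enantiomeric purity. The fallback sets out from anhydride 9 and returns to the route at lactone 14. Cinchona-alkaloid-mediated desymmetrising methanolysis of 9 (quinidine or quinine, MeOH, toluene, −55 °C) should give the hemiester (2R,3S)-4-methoxy-2,3-dimethyl-4-oxobutanoic acid F1. Treatment with EtSH, DCC and DMAP converts it into the thioester methyl (2S,3R)-4-(ethylsulfanyl)-2,3-dimethyl-4-oxobutanoate F2. Fukuyama coupling of this thioester with arylzinc chloride 11 (made from 7 as in step 6; PdCl2(PPh3)2, THF, rt) should give the keto ester methyl (2S,3R)-4-ArB-2,3-dimethyl-4-oxobutanoate F3. Reduction with LiBH(s-Bu)3 and acid-induced lactonisation with loss of methanol then deliver 14.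

2. Step 4. Enantioface discrimination may be poor because ring B is twisted out of the alkene plane by its ortho benzyloxy group, whose oxygen can also bind iridium. The fallback sets out from alkyne 3 and returns at bromide 7; it sets the stereocentre before the ring-C bond is made. Methylalumination of 3 as in step 3 followed by aqueous quench of alane 5 should give 1-(benzyloxy)-4-bromo-2-(prop-1-en-2-yl)benzene F4. Copper-catalysed enantioselective protoboration of this 1,1-disubstituted aryl alkene (CuCl, chiral N-heterocyclic carbene ligand, NaOt-Bu, B2pin2, MeOH) should give the primary boronate 2-[(2R)-2-[2-(benzyloxy)-5-bromophenyl]propyl]-4,4,5,5-tetramethyl-1,3,2-dioxaborolane F5. An iodide-selective B-alkyl Suzuki–Miyaura coupling with 4 (Pd(OAc)2, RuPhos, K3PO4, toluene–water) then gives 7.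

3. Step 7. Felkin control may be insufficient, with hydride attacking the other carbonyl face and giving the lactone with ring B cis to the neighbouring methyl. The fallback replaces kinetic by thermodynamic control; it sets out from keto acid 12 and returns at lactone 14. Unselective reduction (NaBH4, MeOH) and acidification would give 14 together with its benzylic epimer (3S,4R,5S)-5-ArB-3,4-dimethyloxolan-2-one F6. Treatment with TFA in CH2Cl2 should equilibrate the two through reversible ionisation of the lactone benzylic C–O bond (ring-B-stabilised cation) towards the more stable trans lactone 14.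

Further compounds
F1 | step 6 | (2R,3S)-4-methoxy-2,3-dimethyl-4-oxobutanoic acid | C[C@@H](C(=O)O)[C@H](C)C(=O)OC
F2 | step 6 | methyl (2S,3R)-4-(ethylsulfanyl)-2,3-dimethyl-4-oxobutanoate | C[C@@H](C(=O)SCC)[C@H](C)C(=O)OC
F3 | step 6 | methyl (2S,3R)-4-{4-(benzyloxy)-3-[(2R)-1-[4-(benzyloxy)phenyl]propan-2-yl]phenyl}-2,3-dimethyl-4-oxobutanoate | C[C@@H](C(=O)c1ccc(OCc2ccccc2)c([C@H](C)Cc2ccc(OCc3ccccc3)cc2)c1)[C@H](C)C(=O)OC
F4 | step 4 | 1-(benzyloxy)-4-bromo-2-(prop-1-en-2-yl)benzene | C=C(C)c1cc(Br)ccc1OCc1ccccc1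
F5 | step 4 | 2-[(2R)-2-[2-(benzyloxy)-5-bromophenyl]propyl]-4,4,5,5-tetramethyl-1,3,2-dioxaborolane | C[C@H](CB1OC(C)(C)C(C)(C)O1)c1cc(Br)ccc1OCc1ccccc1
F6 | step 7 | (3S,4R,5S)-5-{4-(benzyloxy)-3-[(2R)-1-[4-(benzyloxy)phenyl]propan-2-yl]phenyl}-3,4-dimethyloxolan-2-one | C[C@@H]1[C@H](C)C(=O)O[C@@H]1c1ccc(OCc2ccccc2)c([C@H](C)Cc2ccc(OCc3ccccc3)cc2)c1
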